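Labdane numbering is used throughout.

**Cuts.** The retrosynthesis cuts C12–C13 (side chain to butenolide), the C6 acetate, C4–C18 and C4–C19 (gem-dimethyl back to a C4 ketone), C8=C9 (ring B), and last C5–C6 together with C9–C10.
**Enabling feature.** In ring A the neighbours C10 (quaternary, methyl-bearing) and C5 (fusion CH) each hold one arm of ring B, C9 and C6. C4 flanks C5, so C10–C5–C4 maps onto the β-carbon, α-carbon and carbonyl carbon of 3-methylcyclohex-2-enone.
**Forward order.** Ring A is bought. One flask attaches the C9 alkenyl arm and the C6 aldehyde arm. Ring B then closes by metathesis at C8=C9, C4=O becomes CMe2, C6 is reset and acetylated, and the intact butenolide ring is joined last at C12.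
**Stereochemistry.** C10 comes from a chiral copper–NHC catalyst. C5 comes from aldol attack anti to the new alkenyl group, which gives the trans fusion. C6 comes from α-face hydride addition to the 6-ketone, whose β-face is closed by the axial C19 and C20 methyls.

Key step: step 4

Remark: C17 is the methyl on C8, C18/C19 are the methyls on C4, and C20 is the methyl on C10. Aldol 8 is drawn with the 6S carbinol that a closed transition state predicts; C6 is flattened at ketone 15, so its configuration before that point does not affect the outcome.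

Step 1
Reactants: 1 but-3-yn-1-ol
Product: 2 triisopropyl(but-3-yn-1-yloxy)silane
Conditions: TIPSCl, imidazole, CH2Cl2, 0 °C to rt
Reagents that add atoms: chlorotriisopropylsilane, CC(C)[Si](Cl)(C(C)C)C(C)C
Why: Imidazole-promoted silylation of a primary alcohol, with TIPS chosen because it outlasts the acetic acid medium of step 9 and the TES cleavage there, and carries no arene that platinum could saturate.

Step 2
Reactants: 2 triisopropyl(but-3-yn-1-yloxy)silane
Product: 3 diisobutyl[4-(triisopropylsilyloxy)but-1-en-2-yl]aluminium (kept as a THF stock solution under argon)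
Conditions: DIBAL-H (0.95 equiv), Ni(dppp)Cl2 (3 mol %), THF, 0 to 22 °C
Reagents that add atoms: diisobutylaluminium hydride, CC(C)C[AlH]CC(C)C
Why: Nickel-catalysed α-selective hydroalumination of a terminal alkyne, in which the bidentate phosphine places aluminium on the internal carbon to give the 1,1-disubstituted alkenylalane, and the slight deficit of hydride leaves nothing to reduce 5 or 6 later.

Step 3
Reactants: 4 3-methylbut-3-en-1-ol
Product: 5 3-methylbut-3-enal (dried solution, used the same day)
Conditions: Dess–Martin periodinane, NaHCO3, CH2Cl2, 0 °C to rt; silica plug (pentane–Et2O), cold concentration, 4 Å MS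
Reagents that add atoms: none
Why: Buffered Dess–Martin oxidation is neutral and fast, so the β,γ-unsaturated aldehyde should form without drift of the alkene into conjugation.

Step 4
Reactants: 6 3-methylcyclohex-2-en-1-one; 3 diisobutyl[4-(triisopropylsilyloxy)but-1-en-2-yl]aluminium; 5 3-methylbut-3-enal
Product: 8 (2S,3S)-2-[(1S)-1-hydroxy-3-methylbut-3-en-1-yl]-3-methyl-3-[4-(triisopropylsilyloxy)but-1-en-2-yl]cyclohexan-1-one, via diisobutylaluminium enolate 7 (not isolated)
Conditions: 6 (1.0 equiv), 3 (1.2 equiv), chiral sulfonate-bridged bidentate NHC–Ag complex (2.5 mol %, antipode giving 10S), Cu(OTf)2 (5 mol %), THF, −30 to 4 °C; then 5 (2.5 equiv), −78 to −40 °C; aq. Rochelle salt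
Reagents that add atoms: none
Why: Al-to-Cu transmetalation gives a chiral NHC–Cu–alkenyl species that binds the enone, adds to the β-carbon and reductively eliminates to form C9–C10, releasing aluminium enolate 7, which is Lewis acidic at Al and only weakly basic, binds aldehyde 5 and forms C5–C6 through a closed six-membered Zimmerman–Traxler transition state. The closest known reactions are the Cu–NHC-catalysed enantioselective conjugate addition of α-substituted alkenylalanes to β-methyl cyclic enones and the tandem conjugate addition–aldol (three-component coupling) of aluminium and zinc enolates with aldehydes. No ring is closed. C10 (S) is set by the catalyst, which selects the enone face; C5 (S) is set by the substrate, because axial attack on the half-chair enolate occurs on the face opposite the bulky alkenyl substituent of C10 and leaves the C6 and C9 arms trans on ring A; C6 follows from the chair transition state of a ring-locked E-enolate, which predicts the anti aldol (6S, the later 6α-alcohol), opposite to the target, so it is not relied on and is reset in steps 10 and 11. The step needs alkenyl rather than isobutyl transfer (sp2 groups pass from Al to Cu faster), 1,4- rather than 1,2-addition (secured by copper), and capture of 5 before it isomerises to the conjugated enal or is eaten by surplus 3 (secured by the low basicity of 7, the low temperature, the small excess of 3 and the larger excess of cheap 5).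

Step 5
Reactants: 8 aldol from step 4
Product: 9 (2S,3S)-3-methyl-2-[(1S)-3-methyl-1-(triethylsilyloxy)but-3-en-1-yl]-3-[4-(triisopropylsilyloxy)but-1-en-2-yl]cyclohexan-1-one
Conditions: TESOTf (1.1 equiv), 2,6-lutidine, CH2Cl2, −78 °C
Reagents that add atoms: triethylsilyl triflate, CC[Si](CC)(CC)OS(=O)(=O)C(F)(F)F
Why: Silyl triflate/lutidine silylation of a hindered secondary carbinol at low temperature blocks retro-aldol and β-elimination in later steps, and TES is chosen because mild acid removes it while the primary TIPS ether stays.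

Step 6
Reactants: 9 bis-silyl diene ketone
Product: 10 (5S,6S,10S)-6α-(triethylsilyloxy)-12-(triisopropylsilyloxy)-13,14,15,16,18,19-hexanorlabd-8-en-4-one (trans-decalone, 5α-H, 10β-CH3)
Conditions: Ru 2-isopropoxybenzylidene catalyst with N,N'-di-o-tolyl NHC (10 mol %), 2,6-dichloro-1,4-benzoquinone (10 mol %), toluene (5 mM), 90 °C, Ar sparge
Reagents that add atoms: none
Why: Ring-closing metathesis of two 1,1-disubstituted alkenes to a tetrasubstituted cyclohexene is the task for which the sterically reduced o-tolyl NHC ruthenium catalysts were devised, the trans-diequatorial arms on ring A hold the alkenes close, loss of ethene drives the closure, and the quinone suppresses Ru–H alkene migration.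

Step 7
Reactants: 10 trans-decalone
Product: 11 (5S,6S,10S)-6α-(triethylsilyloxy)-12-(triisopropylsilyloxy)-13,14,15,16,19-pentanorlabda-4(18),8-diene
Conditions: Cp2TiMe2 (3 equiv), toluene, 75 °C, dark
Reagents that add atoms: dimethyltitanocene, [CH3-].[CH3-].[Ti+4].c1cc[cH-]c1.c1cc[cH-]c1
Why: Petasis methylenation uses a non-basic titanium methylidene that olefinates hindered enolisable ketones, so neither C5 epimerisation nor E1cB loss of the β-silyloxy group (both plausible with a phosphorus ylide) should intervene, and the tetrasubstituted alkene is inert to it.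

Step 8
Reactants: 11 exocyclic methylene compound
Product: 12 (5S,6S,10S)-6α-(triethylsilyloxy)-12-(triisopropylsilyloxy)-18,19-cyclo-13,14,15,16-tetranorlabd-8-ene (C4 spirocyclopropane)
Conditions: Et2Zn, CH2I2 (1:1, 5 equiv each), CH2Cl2, 0 °C to rt
Reagents that add atoms: diiodomethane, ICI
Why: Simmons–Smith cyclopropanation (Furukawa variant) is very sensitive to steric access and should take the exposed exocyclic methylene rather than the Δ8(9) alkene buried beside quaternary C10, and no stereocentre arises because the two cyclopropane CH2 groups are equivalent substituents on C4.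

Step 9
Reactants: 12 spirocyclopropane
Product: 14 (5S,6S,10S)-12-(triisopropylsilyloxy)-13,14,15,16-tetranorlabd-8-en-6α-ol, via gem-dimethyl TES ether 13 (not isolated)
Conditions: H2 (3 atm), PtO2, AcOH, rt; filter; then THF–H2O added, rt to 40 °C
Reagents that add atoms: none
Why: Catalytic hydrogenolysis of a 1,1-dialkylcyclopropane breaks the least hindered CH2–CH2 bond to leave the gem-dimethyl group, hindered tetrasubstituted ring alkenes of this kind resist platinum hydrogenation, and diluting the filtrate to AcOH–THF–H2O gives the classical medium for cleaving a TES ether beside a TIPS ether.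

Step 10
Reactants: 14 6α-alcohol
Product: 15 (5S,10S)-12-(triisopropylsilyloxy)-13,14,15,16-tetranorlabd-8-en-6-one
Conditions: Dess–Martin periodinane, NaHCO3, CH2Cl2, 0 °C
Reagents that add atoms: none
Why: Buffered Dess–Martin oxidation should give the β,γ-unsaturated ketone without acid or base strong enough to pull the alkene into conjugation or to epimerise C5.

Step 11
Reactants: 15 6-ketone
Product: 16 (5S,6R,10S)-12-(triisopropylsilyloxy)-13,14,15,16-tetranorlabd-8-en-6β-ol
Conditions: LiAlH4, Et2O, −78 to 0 °C
Reagents that add atoms: none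
Why: In this substrate-controlled hydride reduction the β-face of the carbonyl is closed by the syn-axial C19 and C20 methyls (the situation of 11-oxo steroids), so hydride arrives from the α-face and sets the axial 6β-alcohol (6R), while fast 1,2-addition in the cold outruns enolisation.

Step 12
Reactants: 16 6β-alcohol
Product: 17 (5S,6R,10S)-6β-acetoxy-12-(triisopropylsilyloxy)-13,14,15,16-tetranorlabd-8-ene
Conditions: Ac2O, DMAP, pyridine, 50 °C
Reagents that add atoms: acetic anhydride, CC(=O)OC(C)=O
Why: DMAP-catalysed acylation with gentle heating overcomes the 1,3-diaxial crowding of the 6β-hydroxyl and retains configuration because the C6–O bond is not touched.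

Step 13
Reactants: 17 acetate TIPS ether
Product: 18 (5S,6R,10S)-6β-acetoxy-13,14,15,16-tetranorlabd-8-en-12-ol
Conditions: HF·pyridine, pyridine, THF, 0 °C to rt
Reagents that add atoms: none
Why: Fluoride-mediated desilylation with buffered HF·pyridine removes the primary TIPS ether under conditions that neither hydrolyse nor shift the acetate.

Step 14
Reactants: 18 primary alcohol
Product: 19 (5S,6R,10S)-6β-acetoxy-12-iodo-13,14,15,16-tetranorlabd-8-ene
Conditions: I2, PPh3, imidazole, CH2Cl2, 0 °C to rt
Reagents that add atoms: iodine, II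
Why: Appel-type iodination converts the unhindered primary alcohol by SN2 displacement of its oxyphosphonium ion, with acetate and alkene as spectators.

Step 15
Reactants: 19 primary iodide; 20 4-bromofuran-2(5H)-one
Product: 22 (5S,6R,10S)-6β-acetoxylabda-8,13-dien-15,16-olide (CNP0128495.1), via alkylzinc iodide 21 (not isolated)
Conditions: Zn dust (activated), LiCl, THF, 40 °C; then 20, Pd(OAc)2 (3 mol %), SPhos (6 mol %), THF, rt to 40 °C
Reagents that add atoms: zinc, [Zn] (held only in intermediate 21)
Why: In this Negishi sp3–sp2 cross-coupling the LiCl-assisted zinc insertion tolerates the acetate, the non-basic alkylzinc does not deprotonate the acidic γ-CH2 of the bromobutenolide, and the bulky biarylphosphine favours reductive elimination over β-hydride elimination.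

**Compound list**

1 | but-3-yn-1-ol | C#CCCO | starting material
2 | triisopropyl(but-3-yn-1-yloxy)silane | C#CCCO[Si](C(C)C)(C(C)C)C(C)C | intermediate
3 | diisobutyl[4-(triisopropylsilyloxy)but-1-en-2-yl]aluminium | C=C(CCO[Si](C(C)C)(C(C)C)C(C)C)[Al](CC(C)C)CC(C)C | intermediate
4 | 3-methylbut-3-en-1-ol | C=C(C)CCO | starting material
5 | 3-methylbut-3-enal | C=C(C)CC=O | intermediate
6 | 3-methylcyclohex-2-en-1-one | CC1=CC(=O)CCC1 | starting material
7 | diisobutylaluminium (3S)-3-methyl-3-[4-(triisopropylsilyloxy)but-1-en-2-yl]cyclohex-1-en-1-olate | CC(C)C[Al](CC(C)C)OC1=C[C@@](C)(C(=C)CCO[Si](C(C)C)(C(C)C)C(C)C)CCC1 | intermediate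
8 | (2S,3S)-2-[(1S)-1-hydroxy-3-methylbut-3-en-1-yl]-3-methyl-3-[4-(triisopropylsilyloxy)but-1-en-2-yl]cyclohexan-1-one | O=C1CCC[C@](C)(C(=C)CCO[Si](C(C)C)(C(C)C)C(C)C)[C@H]1[C@@H](O)CC(C)=C | intermediate
9 | triethylsilyl ether of 8 | O=C1CCC[C@](C)(C(=C)CCO[Si](C(C)C)(C(C)C)C(C)C)[C@H]1[C@@H](O[Si](CC)(CC)CC)CC(C)=C | intermediate
10 | (5S,6S,10S)-6α-(triethylsilyloxy)-12-(triisopropylsilyloxy)-13,14,15,16,18,19-hexanorlabd-8-en-4-one | CC[Si](CC)(CC)O[C@H]1CC(C)=C(CCO[Si](C(C)C)(C(C)C)C(C)C)[C@@]2(C)CCCC(=O)[C@H]12 | intermediate
11 | (5S,6S,10S)-6α-(triethylsilyloxy)-12-(triisopropylsilyloxy)-13,14,15,16,19-pentanorlabda-4(18),8-diene | CC[Si](CC)(CC)O[C@H]1CC(C)=C(CCO[Si](C(C)C)(C(C)C)C(C)C)[C@@]2(C)CCCC(=C)[C@H]12 | intermediate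
12 | C4 spirocyclopropane, (5S,6S,10S)-6α-(triethylsilyloxy)-12-(triisopropylsilyloxy)-18,19-cyclo-13,14,15,16-tetranorlabd-8-ene | CC[Si](CC)(CC)O[C@H]1CC(C)=C(CCO[Si](C(C)C)(C(C)C)C(C)C)[C@@]2(C)CCCC3(CC3)[C@H]12 | intermediate
13 | (5S,6S,10S)-6α-(triethylsilyloxy)-12-(triisopropylsilyloxy)-13,14,15,16-tetranorlabd-8-ene | CC[Si](CC)(CC)O[C@H]1CC(C)=C(CCO[Si](C(C)C)(C(C)C)C(C)C)[C@@]2(C)CCCC(C)(C)[C@H]12 | intermediate
14 | (5S,6S,10S)-12-(triisopropylsilyloxy)-13,14,15,16-tetranorlabd-8-en-6α-ol | O[C@H]1CC(C)=C(CCO[Si](C(C)C)(C(C)C)C(C)C)[C@@]2(C)CCCC(C)(C)[C@H]12 | intermediate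
15 | (5S,10S)-12-(triisopropylsilyloxy)-13,14,15,16-tetranorlabd-8-en-6-one | O=C1CC(C)=C(CCO[Si](C(C)C)(C(C)C)C(C)C)[C@@]2(C)CCCC(C)(C)[C@H]12 | intermediate
16 | (5S,6R,10S)-12-(triisopropylsilyloxy)-13,14,15,16-tetranorlabd-8-en-6β-ol | O[C@@H]1CC(C)=C(CCO[Si](C(C)C)(C(C)C)C(C)C)[C@@]2(C)CCCC(C)(C)[C@H]12 | intermediate
17 | (5S,6R,10S)-6β-acetoxy-12-(triisopropylsilyloxy)-13,14,15,16-tetranorlabd-8-ene | CC(=O)O[C@@H]1CC(C)=C(CCO[Si](C(C)C)(C(C)C)C(C)C)[C@@]2(C)CCCC(C)(C)[C@H]12 | intermediate
18 | (5S,6R,10S)-6β-acetoxy-13,14,15,16-tetranorlabd-8-en-12-ol | CC(=O)O[C@@H]1CC(C)=C(CCO)[C@@]2(C)CCCC(C)(C)[C@H]12 | intermediate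
19 | (5S,6R,10S)-6β-acetoxy-12-iodo-13,14,15,16-tetranorlabd-8-ene | CC(=O)O[C@@H]1CC(C)=C(CCI)[C@@]2(C)CCCC(C)(C)[C@H]12 | intermediate
20 | 4-bromofuran-2(5H)-one | O=C1C=C(Br)CO1 | starting material
21 | [(5S,6R,10S)-6β-acetoxy-13,14,15,16-tetranorlabd-8-en-12-yl]zinc iodide | CC(=O)O[C@@H]1CC(C)=C(CC[Zn]I)[C@@]2(C)CCCC(C)(C)[C@H]12 | intermediate
22 | (5S,6R,10S)-6β-acetoxylabda-8,13-dien-15,16-olide (CNP0128495.1) | CC(=O)O[C@@H]1CC(C)=C(CCC2=CC(=O)OC2)[C@@]2(C)CCCC(C)(C)[C@H]12 | target

Total step count: 15. Longest linear sequence: 14 (steps 1, 2 and 4–15).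

**Steps most likely to fail**

**Risk 1 (step 4).**
- What may go wrong: the enolate carbon sits next to the new quaternary centre and may add too slowly. The aldehyde could then be lost to isomerisation, to hydride transfer from Al–isobutyl groups or to surplus alane. Facial selectivity at C5 may also erode.
- Fallback: the two bond formations are separated in time and the closed metal-enolate aldol is replaced by a Lewis acid aldol on a purified nucleophile.
- The fallback sets out from enolate 7, generated from 3 and 6 as in step 4. TMSOTf at −78 °C converts it into the trimethylsilyl enol ether F1, which is isolated free of aluminium species.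
- A Mukaiyama aldol addition of F1 to 5 follows (BF3·OEt2, CH2Cl2, −78 °C, open transition state, attack again opposite the alkenyl group). Aqueous work-up comes back to the route at 8.
- The C6 configuration stays immaterial because it is erased at 15.

**Risk 2 (step 6).**
- What may go wrong: the ruthenium alkylidene may decompose, or may move the methallyl alkene along the chain, before the neopentyl-type C9 alkene beside quaternary C10 engages. Ring closure would then stall.
- Fallback: alkene–alkene metathesis is replaced by reductive carbonyl–carbonyl coupling, setting out from 9.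
- The C4 ketone is masked with 1,2-bis(trimethylsilyloxy)ethane and catalytic TMSOTf (CH2Cl2, −78 to −20 °C) as the ethylene ketal F2.
- Ozonolysis of both 1,1-disubstituted alkenes (O3, CH2Cl2, −78 °C; Me2S) gives the C8,C9-diketone F3.
- Intramolecular McMurry coupling (TiCl3–DME complex, Zn–Cu, DME, reflux, slow addition) accepts hindered ketones and delivers tetrasubstituted cyclohexenes. It gives the ketal-protected octalin F4.
- Aqueous acetic acid in THF at 40 °C removes the ketal and the TES group to give the 6α-hydroxy decalone F5.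
- Resilylation under the conditions of step 5 comes back to the route at 10.

**Risk 3 (step 8).**
- What may go wrong: the exocyclic alkene is crowded by the C10 methyl on one face and lies next to the C6 silyl ether. Methylene transfer may be slow enough for the Δ8(9) alkene to compete, and the cyclopropane that follows may need forcing hydrogenolysis.
- Fallback: carbenoid addition and hydrogenolysis are replaced by a radical hydromethylation, setting out from 11.
- Iron-hydride hydrogen-atom transfer (Fe(acac)3, PhSiH3, THF–MeOH, rt) to the terminal CH2 is much faster for a 1,1-disubstituted than for a tetrasubstituted alkene. It gives the tertiary C4 radical.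
- This radical adds to formaldehyde N-(octylsulfonyl)hydrazone from the equatorial side to give the sulfonylhydrazide F6.
- Warming in methanol (60 °C) expels sulfinic acid and dinitrogen and leaves the second methyl group. This comes back to the route at 13, which then passes through the aqueous acetic acid stage of step 9 to 14.

**Further compounds**

F1 | step 4 | (S)-trimethyl{[3-methyl-3-(4-(triisopropylsilyloxy)but-1-en-2-yl)cyclohex-1-en-1-yl]oxy}silane | C[Si](C)(C)OC1=C[C@@](C)(C(=C)CCO[Si](C(C)C)(C(C)C)C(C)C)CCC1
F2 | step 6 | ethylene ketal of 9 (1,4-dioxaspiro[4.5]decane) | C1COC2(O1)CCC[C@](C)(C(=C)CCO[Si](C(C)C)(C(C)C)C(C)C)[C@H]2[C@@H](O[Si](CC)(CC)CC)CC(C)=C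
F3 | step 6 | C8,C9-diketone from double ozonolysis of F2 | C1COC2(O1)CCC[C@](C)(C(=O)CCO[Si](C(C)C)(C(C)C)C(C)C)[C@H]2[C@@H](O[Si](CC)(CC)CC)CC(C)=O
F4 | step 6 | ethylene ketal of 10 | CC[Si](CC)(CC)O[C@H]1CC(C)=C(CCO[Si](C(C)C)(C(C)C)C(C)C)[C@@]2(C)CCCC3(OCCO3)[C@H]12
F5 | step 6 | (5S,6S,10S)-6α-hydroxy-12-(triisopropylsilyloxy)-13,14,15,16,18,19-hexanorlabd-8-en-4-one | O[C@H]1CC(C)=C(CCO[Si](C(C)C)(C(C)C)C(C)C)[C@@]2(C)CCCC(=O)[C@H]12
F6 | step 8 | N'-(octylsulfonyl)hydrazide at C18 of 13 (4α-CH2NHNHSO2C8H17, 4β-CH3) | CC[Si](CC)(CC)O[C@H]1CC(C)=C(CCO[Si](C(C)C)(C(C)C)C(C)C)[C@@]2(C)CCC[C@@](C)(CNNS(=O)(=O)CCCCCCCC)[C@H]12
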